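Remark on the chemistry: the rings are lettered A (methyl ester end), B (middle) and C (dihydroxy end), and each ring is numbered from the carbon bearing its carboxyl carbon (C1), so every ring has oxygen at C2 and C4 and methyl at C6.

## Analysis of the target

The target is an achiral tridepside: three orcinol-type benzene rings joined head to tail by two aryl ester bridges, ending in a methyl ester on one side and a free resorcinol unit on the other. Ring A is a methyl 2-methoxy-6-methylbenzoate acylated on its C4 oxygen, ring B is a 2-methoxy-6-methylbenzoyl unit acylated on its own C4 oxygen, and ring C is a 2,4-dihydroxy-6-methylbenzoyl unit. There is no stereocenter and no ring to close, so the task is one of connectivity and of telling six ring oxygens apart: two are methyl ethers, two are acylated and two are free phenols. Each of the three carbonyl carbons lies between an ortho methyl group and an ortho oxygen substituent, so every ester is hard to make from its acid, and the ring A phenol that must be acylated is deactivated by its para ester. The sensitive groups are the two aryl esters, which are activated esters and can exchange with phenoxides or alkoxides, and the ring C phenols, which would compete as nucleophiles if left free during assembly. The plan rests on the carbonyl carbon between ring B C1 and the oxygen on ring A C4: it is a single carbon bonded to one aryl carbon and one phenol oxygen, so it can be delivered as carbon monoxide between an iodide at ring B C1 and the ring A phenol.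

## Retrosynthetic reasoning

**16 to 15.** The two free hydroxyls on ring C are masked as benzyl ethers in 15. Free, they would compete with the intended phenol in every acylation and in the carbonylation. Benzyl is chosen because it survives base, acyl chloride formation and palladium under 14, and is removed by neutral hydrogenolysis, which leaves the two aryl esters and the methyl ester alone. The forward step only has to break two benzylic C–O bonds.

**15 to 10, 13 and 14.** Both bonds to the ring B carbonyl carbon are cut: ring B C1–C(=O) and C(=O)–O on ring A C4. This cut divides the molecule into halves of similar size, 10 (rings B and C) and 13 (ring A). It also removes the hardest classical operation, the activation of a ring B benzoic acid between its methoxy and methyl groups toward a deactivated phenol. Cutting only the acyl–oxygen bond would bring that problem back. Applying the carbonylation logic at the ring C carbonyl instead would leave the ring B to ring A ester to be made the classical way. The forward reaction has to insert palladium into the C–I bond of 10, take up 14, and hand the resulting aroyl group to the phenoxide of 13 without disturbing the ester already present.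

**10 to 4 and 8 (through 9).** The acyl–oxygen bond between the ring C carbonyl and the ring B C4 oxygen is cut. This ester is made early and classically: 8 has only hydrogens ortho to its hydroxyl, and 4 can be driven as its chloride 9 because neither partner carries anything fragile at that stage. The iodine in 8 is inert to acylation. The steric hindrance that makes this ester slow to form then protects it from exchange in the carbonylation.

**8 to 7, 6 and 5.** The C–I bond at the ring carbon between methoxy and methyl is cut. Phenol 5 already has the ring B oxygen pattern, one methyl ether and one free hydroxyl. All three open positions of 5 are activated, so the iodination is steered sterically: in the bulky silyl ether 6 the two positions next to the silyloxy group are shielded, leaving the carbon para to it. Desilylation of 7 then frees 8.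

**4 to 3, 1 and 2.** The ring C acid comes from its methyl ester 3 by saponification, and 3 from double O-benzylation of 1 with 2. Ester 1 supplies the whole ring C carbon skeleton and oxygen pattern.

**13 to 12, 11, 1 and 2.** Ring A needs methyl on O2 and hydrogen on O4, the reverse of the innate reactivity of 1, whose C4 hydroxyl alkylates first. The C4 hydroxyl is therefore benzylated with 2 (11), the chelated C2 hydroxyl is methylated (12), and the benzyl group is removed (13).

## Alternatives that were turned down

**Alternative 1:** Ring C is built last on the finished ring A–ring B depside instead of being brought in as an aromatic.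
- **Disconnection:** four ring C bonds are removed (C1–C2, C2–C3, C4–C5, C5–C6). This leads back to the diazoketone 3-methoxy-4-{[3-methoxy-4-(methoxycarbonyl)-5-methylphenoxy]carbonyl}-5-methylphenyl (2E)-5-diazo-3-methyl-4-oxopent-2-enoate A1 and to (triisopropylsilyloxy)ethyne A2.
- **Forward key step:** photolysis of A1 triggers a Wolff rearrangement in which the vinyl group shifts to the diazo carbon (C5–C6). The vinylketene adds A2 in a (2+2) fashion (C2–C3 and C4–C5). The cyclobutenone opens, and a six-electron electrocyclisation (C1–C2) followed by tautomerisation gives the ring C 4-O-triisopropylsilyl ether A3 of target 16. One desilylation would finish.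
- **For:** the mechanism fixes the substitution pattern. Ring C appears with its two oxygens already differentiated and needs no benzyl groups. The ring C ester is formed on an unhindered alkenoic acid. On protecting-group economy for ring C this plan is stronger than the chosen one, which spends two benzylations and a hydrogenolysis.
- **Against:** ring C is the ring whose acid is most cheaply available from 1, so the most elaborate chemistry goes to the easiest fragment. The hindered ring B to ring A ester must still be made beforehand by other means. A1 carries two aryl benzoate units that can undergo photo-Fries rearrangement under the same irradiation. A1 requires acyl chloride and diazoalkane chemistry on an advanced intermediate, and A2 is a sensitive reagent.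
- **Comparison:** the sequence is linear with its riskiest step at the end. The chosen plan is convergent, uses only preformed aromatic rings and puts its key step on the bond that is actually hard to make.

**Alternative 2:** Ring A is made from a pyrone.
- **Disconnection:** ring A bonds C3–C4 and C5–C6 are cut, leading to methyl 4-methoxy-6-methyl-2-oxo-2H-pyran-5-carboxylate A4 and 1,1-bis(trimethylsilyloxy)ethene A5.
- **Forward key step:** a (4+2) cycloaddition across pyrone C3 and C6, decarboxylative cycloreversion of the bridged lactone and loss of one silyloxy group give methyl 4-hydroxy-2-methoxy-6-methylbenzoate A6, the same structure as 13.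
- **For:** the methoxy group comes from the pyrone and the hydroxyl from the ketene acetal, so no protecting groups are needed. If A4 were at hand, this would reach the ring A phenol in one step against three from 1, so on step count for this fragment it could be shorter.
- **Against:** A4 is not a stock compound and needs its own synthesis. It is a push–pull diene, its 4-methoxy group opposing the ester activation, and its C6 terminus is fully substituted, so the cycloaddition with A5 should be slow. The product is the least demanding compound of the whole problem, and neither depside bond is addressed.
- **Comparison:** this is a fragment preparation, not a solution for the target, and it would still need the chosen carbonylation or an equivalent to go further. The chosen plan reaches 13 by three routine steps and reserves the inventive step for the union of the halves.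

**Alternative 3:** Ring B is made by cycloaddition.
- **Disconnection:** ring B bonds C1–C2 and C5–C6 are cut, giving 1,1-dimethoxy-3-(trimethylsilyloxy)buta-1,3-diene A7 and 3-methoxy-4-(methoxycarbonyl)-5-methylphenyl but-2-ynoate A8, the butynoate of 13.
- **Forward key step:** Diels–Alder addition, with the nucleophilic methylene terminus of A7 bonding to the methyl-bearing alkyne carbon, then loss of one methoxy group and the silyl group, gives 3-methoxy-4-(methoxycarbonyl)-5-methylphenyl 4-hydroxy-2-methoxy-6-methylbenzoate A9.
- **For:** the regiochemistry is the innate one. The ring B to ring A ester is formed on an unhindered alkynoic acid before the ortho substituents exist. On the central difficulty this plan is as strong as the chosen one, and it needs neither palladium nor carbon monoxide pressure.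
- **Against:** a but-2-ynoate is a sluggish dienophile because of its β-methyl group. A8 is an activated aryl ester and Michael acceptor facing a strongly nucleophilic, thermally and hydrolytically labile diene, so conjugate addition without ring closure and acyl transfer with loss of 13 are likely competitors. After A9, ring C still has to be attached and deprotected by conventional acylation.
- **Comparison:** the sequence is linear with the key step in the middle, and ring B is built from scratch although 5 already contains it. The chosen plan is convergent, takes all three rings from cheap aromatic stock, and its key step is the last skeleton-forming event.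

Key step: step 10

## Route

Step 1
Reactants: 1 methyl orsellinate (methyl 2,4-dihydroxy-6-methylbenzoate); 2 benzyl bromide
Product: 3 methyl 2,4-bis(benzyloxy)-6-methylbenzoate
Conditions: 2 (2.5 equiv), K2CO3, DMF, 70 °C
Reagents that add atoms: none
Why: Williamson etherification of both phenols; the hydrogen-bonded C2 hydroxyl reacts under these forcing conditions (excess 2, polar aprotic solvent, heat), and the hindered methyl ester is inert to carbonate.

Step 2
Reactants: 3 methyl 2,4-bis(benzyloxy)-6-methylbenzoate
Product: 4 2,4-bis(benzyloxy)-6-methylbenzoic acid
Conditions: KOH, DMSO/H2O, 90 °C; then aq. HCl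
Reagents that add atoms: potassium hydroxide, [K+].[OH-]
Why: Saponification of a 2,6-disubstituted benzoate; poorly solvated hydroxide in hot aqueous DMSO should overcome the steric shielding of the carbonyl, and benzyl ethers are stable to base.

Step 3
Reactants: 5 3-methoxy-5-methylphenol
Product: 6 triisopropyl(3-methoxy-5-methylphenoxy)silane
Conditions: TIPSCl, imidazole, DMF, rt
Reagents that add atoms: chlorotriisopropylsilane, CC(C)[Si](Cl)(C(C)C)C(C)C
Why: O-Silylation of a phenol with a silyl chloride and imidazole; the bulky group is installed to steer the iodination in step 4.

Step 4
Reactants: 6 triisopropyl(3-methoxy-5-methylphenoxy)silane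
Product: 7 (4-iodo-3-methoxy-5-methylphenoxy)triisopropylsilane
Conditions: NIS, MeCN, 0 °C to rt, dark
Reagents that add atoms: N-iodosuccinimide, O=C1CCC(=O)N1I
Why: Electrophilic aromatic iodination; all three free positions are electronically activated, but the two that flank the triisopropylsilyloxy group are shielded by it, so iodine should enter para to the silyloxy oxygen, between methoxy and methyl.

Step 5
Reactants: 7 (4-iodo-3-methoxy-5-methylphenoxy)triisopropylsilane
Product: 8 4-iodo-3-methoxy-5-methylphenol
Conditions: Bu4NF, AcOH, THF, 0 °C
Reagents that add atoms: none
Why: Fluoride-induced cleavage of an aryl silyl ether, driven by Si–F bond formation; the acetic acid buffer keeps the electron-rich iodophenol from standing as its phenoxide.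

Step 6
Reactants: 4 2,4-bis(benzyloxy)-6-methylbenzoic acid; 8 4-iodo-3-methoxy-5-methylphenol
Product: 10 4-iodo-3-methoxy-5-methylphenyl 2,4-bis(benzyloxy)-6-methylbenzoate, via 2,4-bis(benzyloxy)-6-methylbenzoyl chloride 9 (not isolated)
Conditions: (COCl)2, DMF (cat.), CH2Cl2, 0 °C to rt; evaporate; then 8, Et3N, DMAP (cat.), CH2Cl2, 0 °C to rt
Reagents that add atoms: none
Why: Acyl chloride formation through the chloroiminium species from oxalyl chloride and DMF, then DMAP-catalysed nucleophilic acyl substitution by a phenol that has only hydrogens ortho to its hydroxyl; aryl iodide and benzyl ethers are inert.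

Step 7
Reactants: 1 methyl orsellinate; 2 benzyl bromide
Product: 11 methyl 4-(benzyloxy)-2-hydroxy-6-methylbenzoate
Conditions: 2 (1.05 equiv), K2CO3, acetone, reflux
Reagents that add atoms: none
Why: Regioselective Williamson monoalkylation; the C4 hydroxyl is free and more acidic, whereas the C2 hydroxyl is held in a hydrogen bond to the ester carbonyl and reacts much more slowly with one equivalent of 2.

Step 8
Reactants: 11 methyl 4-(benzyloxy)-2-hydroxy-6-methylbenzoate
Product: 12 methyl 4-(benzyloxy)-2-methoxy-6-methylbenzoate
Conditions: MeI, K2CO3, DMF, 60 °C
Reagents that add atoms: iodomethane, CI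
Why: Williamson methylation of the chelated phenol, which yields to excess iodomethane in a polar aprotic solvent with heating.

Step 9
Reactants: 12 methyl 4-(benzyloxy)-2-methoxy-6-methylbenzoate
Product: 13 methyl 4-hydroxy-2-methoxy-6-methylbenzoate
Conditions: H2 (1 atm), 10% Pd/C, EtOAc, rt
Reagents that add atoms: none
Why: Catalytic hydrogenolysis of a benzyl aryl ether; methyl ester and methyl ether are inert.

Step 10
Reactants: 10 4-iodo-3-methoxy-5-methylphenyl 2,4-bis(benzyloxy)-6-methylbenzoate; 13 methyl 4-hydroxy-2-methoxy-6-methylbenzoate; 14 carbon monoxide
Product: 15 3-methoxy-4-{[3-methoxy-4-(methoxycarbonyl)-5-methylphenoxy]carbonyl}-5-methylphenyl 2,4-bis(benzyloxy)-6-methylbenzoate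
Conditions: Pd(OAc)2 (5 mol %), Xantphos (7.5 mol %), Et3N (3 equiv), CO (5 bar), toluene, 90 °C
Reagents that add atoms: none
Why: Pd(OAc)2 is reduced in the flask to a Xantphos-bound zerovalent palladium species that inserts into the C–I bond of 10 at ring B C1; 14 then coordinates and migratory insertion gives an aroyl divalent palladium iodide, a step that the two ortho substituents help because it relieves crowding at the metal. Et3N deprotonates 13, the phenoxide replaces iodide on palladium, and C–O reductive elimination from the wide-bite-angle complex should release 15 and return zerovalent palladium, the amine ending as its hydroiodide. The closest known reaction type is the palladium-catalysed aryloxycarbonylation of aryl iodides with phenols and carbon monoxide. No ring is closed and no stereocenter is formed; two skeletal bonds are made, ring B C1–C(=O) and C(=O)–O on ring A C4. Three selectivities are needed: carbonyl insertion must outrun direct aryl–oxygen coupling, which the CO pressure and the slow aryl–oxygen reductive elimination on this ligand should secure; the phenoxide must not exchange into the existing ring C ester or the methyl ester, both of which have two ortho substituents shielding the acyl carbon; and the benzyl ethers must survive, which they should because no hydride source is present. The iodide is used so that oxidative addition at the doubly flanked carbon is fast at this temperature.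

Step 11
Reactants: 15 3-methoxy-4-{[3-methoxy-4-(methoxycarbonyl)-5-methylphenoxy]carbonyl}-5-methylphenyl 2,4-bis(benzyloxy)-6-methylbenzoate
Product: 16 3-methoxy-4-{[3-methoxy-4-(methoxycarbonyl)-5-methylphenoxy]carbonyl}-5-methylphenyl 2,4-dihydroxy-6-methylbenzoate (target, CNP0514431.0)
Conditions: H2 (1 atm), 10% Pd/C, EtOAc, rt
Reagents that add atoms: none
Why: Catalytic hydrogenolysis of the two benzyl aryl ethers under neutral conditions; aryl esters and the methyl ester are inert to H2, and the non-nucleophilic solvent prevents acyl exchange at the depside links.

## Compound list

1 | methyl orsellinate (methyl 2,4-dihydroxy-6-methylbenzoate) | COC(=O)c1c(C)cc(O)cc1O | starting material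
2 | benzyl bromide | BrCc1ccccc1 | starting material
3 | methyl 2,4-bis(benzyloxy)-6-methylbenzoate | COC(=O)c1c(C)cc(OCc2ccccc2)cc1OCc1ccccc1 | intermediate
4 | 2,4-bis(benzyloxy)-6-methylbenzoic acid | OC(=O)c1c(C)cc(OCc2ccccc2)cc1OCc1ccccc1 | intermediate
5 | 3-methoxy-5-methylphenol | COc1cc(C)cc(O)c1 | starting material
6 | triisopropyl(3-methoxy-5-methylphenoxy)silane | COc1cc(C)cc(O[Si](C(C)C)(C(C)C)C(C)C)c1 | intermediate
7 | (4-iodo-3-methoxy-5-methylphenoxy)triisopropylsilane | COc1cc(O[Si](C(C)C)(C(C)C)C(C)C)cc(C)c1I | intermediate
8 | 4-iodo-3-methoxy-5-methylphenol | COc1cc(O)cc(C)c1I | intermediate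
9 | 2,4-bis(benzyloxy)-6-methylbenzoyl chloride (not isolated) | ClC(=O)c1c(C)cc(OCc2ccccc2)cc1OCc1ccccc1 | intermediate
10 | 4-iodo-3-methoxy-5-methylphenyl 2,4-bis(benzyloxy)-6-methylbenzoate | Cc1cc(OC(=O)c2c(C)cc(OCc3ccccc3)cc2OCc2ccccc2)cc(OC)c1I | intermediate
11 | methyl 4-(benzyloxy)-2-hydroxy-6-methylbenzoate | COC(=O)c1c(C)cc(OCc2ccccc2)cc1O | intermediate
12 | methyl 4-(benzyloxy)-2-methoxy-6-methylbenzoate | COC(=O)c1c(C)cc(OCc2ccccc2)cc1OC | intermediate
13 | methyl 4-hydroxy-2-methoxy-6-methylbenzoate | COC(=O)c1c(C)cc(O)cc1OC | intermediate
14 | carbon monoxide | [C-]#[O+] | starting material
15 | 3-methoxy-4-{[3-methoxy-4-(methoxycarbonyl)-5-methylphenoxy]carbonyl}-5-methylphenyl 2,4-bis(benzyloxy)-6-methylbenzoate | COC(=O)c1c(C)cc(OC(=O)c2c(C)cc(OC(=O)c3c(C)cc(OCc4ccccc4)cc3OCc3ccccc3)cc2OC)cc1OC | intermediate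
16 | 3-methoxy-4-{[3-methoxy-4-(methoxycarbonyl)-5-methylphenoxy]carbonyl}-5-methylphenyl 2,4-dihydroxy-6-methylbenzoate | COC(=O)c1c(C)cc(OC(=O)c2c(C)cc(OC(=O)c3c(C)cc(O)cc3O)cc2OC)cc1OC | target

## Step count and least certain steps

Total step count: 11. Longest linear sequence: 6 steps (5 to 16 through steps 3, 4, 5, 6, 10 and 11). The ring C arm (steps 1, 2, 6, 10, 11) and the ring A arm (steps 7, 8, 9, 10, 11) are five steps each.

**Step 10 (key step).** The most likely failure is slow capture of the doubly ortho-substituted aroylpalladium species by a weakly nucleophilic, para-ester phenoxide. While that intermediate waits, the catalyst can decompose, the iodide can be reduced off, or the phenoxide can exchange into an aryl ester and scramble the depside links. The fallback abandons the carbonylation and assembles the depside chain iteratively. It sets out from 12 and comes back to the route at 15. Saponification of 12 (KOH, aqueous DMSO, heat) should give 4-(benzyloxy)-2-methoxy-6-methylbenzoic acid F1. Coupling F1 with 13 by trifluoroacetic anhydride in toluene proceeds through a mixed anhydride that ionises to an alkoxy-stabilised acylium ion, which is not subject to the ortho blockade. This should give methyl 4-{[4-(benzyloxy)-2-methoxy-6-methylbenzoyl]oxy}-2-methoxy-6-methylbenzoate F2. Hydrogenolysis (H2, Pd/C, EtOAc) would free 3-methoxy-4-(methoxycarbonyl)-5-methylphenyl 4-hydroxy-2-methoxy-6-methylbenzoate F3. Acylation of F3 with chloride 9, prepared from 4 as in step 6 (Et3N, DMAP, CH2Cl2), would deliver 15.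

**Step 4.** Iodination may be poorly regioselective: the position para to the methoxy group is electronically at least as activated as the desired one, and only the bulk of the silyl group argues against it. Partial desilylation by adventitious acid would erode that control further. The fallback fixes the position through nitrogen and sets out from 5, returning at 8. Nitrosation of 5 (NaNO2, aqueous AcOH, 0 °C) is strongly para-selective for phenols and should give 3-methoxy-5-methyl-4-nitrosophenol F4. Reduction (Na2S2O4, aqueous base) would give 4-amino-3-methoxy-5-methylphenol F5. Diazotisation (NaNO2, H2SO4, 0 °C) followed by KI in a Sandmeyer-type iodination would give 8.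

**Step 2.** Hydrolysis may stall because hydroxide has to attack a carbonyl flanked by methyl and benzyloxy groups, and prolonged heating in strong base invites decomposition. The fallback avoids acyl substitution by hydroxide and goes through the aldehyde oxidation level, setting out from 3 and returning at 4. Reduction of 3 with LiAlH4 in THF should give [2,4-bis(benzyloxy)-6-methylphenyl]methanol F6. Oxidation with MnO2 in CH2Cl2 would give 2,4-bis(benzyloxy)-6-methylbenzaldehyde F7. Pinnick oxidation (NaClO2, NaH2PO4, 2-methyl-2-butene, t-BuOH/H2O) would give 4.

**Step 7.** Discrimination between the two hydroxyls of 1 may be incomplete, so over-alkylation to the bis(benzyl) ether competes; that over-alkylated material is compound 3 and can be used in the ring C arm. The fallback reverses the logic from selective protection to selective deprotection, setting out from 3 and returning at 11. Treating 3 with MgBr2·OEt2 in toluene/Et2O at reflux should cleave only the benzyl ether ortho to the ester, because magnesium chelates between the carbonyl oxygen and that ether oxygen and bromide then attacks the activated benzylic carbon. No compound outside the list is made (F0).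

## Further compounds

F1 | step 10 | 4-(benzyloxy)-2-methoxy-6-methylbenzoic acid | OC(=O)c1c(C)cc(OCc2ccccc2)cc1OC
F2 | step 10 | methyl 4-{[4-(benzyloxy)-2-methoxy-6-methylbenzoyl]oxy}-2-methoxy-6-methylbenzoate | COC(=O)c1c(C)cc(OC(=O)c2c(C)cc(OCc3ccccc3)cc2OC)cc1OC
F3 | step 10 | 3-methoxy-4-(methoxycarbonyl)-5-methylphenyl 4-hydroxy-2-methoxy-6-methylbenzoate | COC(=O)c1c(C)cc(OC(=O)c2c(C)cc(O)cc2OC)cc1OC
F4 | step 4 | 3-methoxy-5-methyl-4-nitrosophenol | COc1cc(O)cc(C)c1N=O
F5 | step 4 | 4-amino-3-methoxy-5-methylphenol | COc1cc(O)cc(C)c1N
F6 | step 2 | [2,4-bis(benzyloxy)-6-methylphenyl]methanol | OCc1c(C)cc(OCc2ccccc2)cc1OCc1ccccc1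
F7 | step 2 | 2,4-bis(benzyloxy)-6-methylbenzaldehyde | O=Cc1c(C)cc(OCc2ccccc2)cc1OCc1ccccc1
F0 | step 7 | none | none
A1 | alternative 1 | 3-methoxy-4-{[3-methoxy-4-(methoxycarbonyl)-5-methylphenoxy]carbonyl}-5-methylphenyl (2E)-5-diazo-3-methyl-4-oxopent-2-enoate | COC(=O)c1c(C)cc(OC(=O)c2c(C)cc(OC(=O)/C=C(\C)C(=O)C=[N+]=[N-])cc2OC)cc1OC
A2 | alternative 1 | (triisopropylsilyloxy)ethyne | C#CO[Si](C(C)C)(C(C)C)C(C)C
A3 | alternative 1 | 3-methoxy-4-{[3-methoxy-4-(methoxycarbonyl)-5-methylphenoxy]carbonyl}-5-methylphenyl 2-hydroxy-6-methyl-4-[(triisopropylsilyl)oxy]benzoate | COC(=O)c1c(C)cc(OC(=O)c2c(C)cc(OC(=O)c3c(C)cc(O[Si](C(C)C)(C(C)C)C(C)C)cc3O)cc2OC)cc1OC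
A4 | alternative 2 | methyl 4-methoxy-6-methyl-2-oxo-2H-pyran-5-carboxylate | COC(=O)C1=C(C)OC(=O)C=C1OC
A5 | alternative 2 | 1,1-bis(trimethylsilyloxy)ethene | C=C(O[Si](C)(C)C)O[Si](C)(C)C
A6 | alternative 2 | methyl 4-hydroxy-2-methoxy-6-methylbenzoate | COC(=O)c1c(C)cc(O)cc1OC
A7 | alternative 3 | 1,1-dimethoxy-3-(trimethylsilyloxy)buta-1,3-diene | COC(OC)=CC(=C)O[Si](C)(C)C
A8 | alternative 3 | 3-methoxy-4-(methoxycarbonyl)-5-methylphenyl but-2-ynoate | CC#CC(=O)Oc1cc(C)c(C(=O)OC)c(OC)c1
A9 | alternative 3 | 3-methoxy-4-(methoxycarbonyl)-5-methylphenyl 4-hydroxy-2-methoxy-6-methylbenzoate | COC(=O)c1c(C)cc(OC(=O)c2c(C)cc(O)cc2OC)cc1OC
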